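**Retrosynthetic overview**
- The strategy rests on the pyran oxygen O1, which links the quaternary stereocentre C2 to the aryl carbon C8a. The pyran ring is closed last at O1–C8a by palladium-catalysed aryl etherification of an acyclic (R)-tertiary alcohol, so C2 is set before the ring exists and its C–O bond is never broken.
- After ring closure: thiolate O-demethylation at C6, then magnesium-mediated ortho-formylation at C5.
- The tertiary alcohol comes from an (S)-2-substituted glycidol, opened at its CH2 by a benzylic Grignard reagent (C3–C4 bond), followed by CH2OH → CH3. The glycidol comes from Sharpless epoxidation of a 2-methylidene alcohol made from methallyl alcohol dianion and (2E,6E)-farnesyl bromide.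
- The arene is the symmetric 4-bromo-3,5-dimethylanisole: one methyl becomes C4, the other stays as the C8 methyl, and the bromine already sits at C8a.
- Ring order: benzene ring purchased; pyran ring formed in step 7, the only ring-forming step.

Key step: step 7

**Step 1**
Reactants: 1 2-methylprop-2-en-1-ol (methallyl alcohol); 2 (2E,6E)-farnesyl bromide
Product: 4 (5E,9E)-6,10,14-trimethyl-2-methylidenepentadeca-5,9,13-trien-1-ol, via methallyl alcohol dianion 3 (not isolated)
Conditions: 1 (1.3 equiv), n-BuLi (2.9 equiv), TMEDA, Et2O–hexane, 0 °C to rt; then 2, THF, −78 to 0 °C; H2O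
Reagents that add atoms: none
Why: Alkylation of the methallyl alcohol dianion: n-BuLi/TMEDA removes the O–H and one allylic methyl proton to give a 2-(oxidomethyl)allyl-lithium whose two CH2 termini are equivalent, and SN2 attack on the primary allylic bromide should form the CH2–CH2 bond between the C4 unit and the farnesyl unit without touching the E-alkenes.

**Step 2**
Reactants: 4 (5E,9E)-6,10,14-trimethyl-2-methylidenepentadeca-5,9,13-trien-1-ol
Product: 5 [(2S)-2-[(3E,7E)-4,8,12-trimethyltrideca-3,7,11-trien-1-yl]oxiran-2-yl]methanol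
Conditions: Ti(OiPr)4 (10 mol %), L-(+)-diethyl tartrate (12 mol %), t-BuOOH (2 equiv, anhydrous), 4 Å MS, CH2Cl2, −20 °C
Reagents that add atoms: tert-butyl hydroperoxide, CC(C)(C)OO
Why: Sharpless asymmetric epoxidation: the titanium–tartrate complex binds the allylic hydroxyl and so epoxidises only the 1,1-disubstituted allylic alkene, and L-(+)-diethyl tartrate delivers oxygen to the face that gives the 2S epoxide (the same face that turns allyl alcohol into (S)-glycidol), which sets the future C2 stereocentre.

**Step 3**
Reactants: 6 4-bromo-3,5-dimethylanisole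
Product: 7 2-bromo-1-(bromomethyl)-5-methoxy-3-methylbenzene
Conditions: NBS (1.0 equiv), AIBN (5 mol %), PhCF3, 80 °C
Reagents that add atoms: N-bromosuccinimide, O=C1CCC(=O)N1Br
Why: Wohl–Ziegler radical bromination: the two methyl groups of 6 are equivalent by symmetry, so one equivalent of NBS under radical initiation in a non-polar solvent should give a single benzylic monobromide, the low steady-state Br2 concentration disfavouring ring bromination ortho to the methoxy group.

**Step 4**
Reactants: 7 2-bromo-1-(bromomethyl)-5-methoxy-3-methylbenzene; 5 [(2S)-2-[(3E,7E)-4,8,12-trimethyltrideca-3,7,11-trien-1-yl]oxiran-2-yl]methanol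
Product: 9 (2R,5E,9E)-2-[2-(2-bromo-5-methoxy-3-methylphenyl)ethyl]-6,10,14-trimethylpentadeca-5,9,13-triene-1,2-diol, via benzylic Grignard reagent 8 (not isolated)
Conditions: 7 (3 equiv), Mg turnings, Et2O, 0 °C, slow addition; then 5, CuI (10 mol %), THF, −40 to 0 °C; aq. NH4Cl
Reagents that add atoms: none
Why: Grignard formation followed by copper-catalysed epoxide opening: magnesium inserts into the benzylic C–Br bond much faster than into the aryl C–Br bond, the first equivalent of 8 only deprotonates the hydroxyl of 5, and the benzylcopper species formed with CuI attacks the unsubstituted epoxide CH2 by SN2, forming the future C3–C4 bond while the four bonds of the quaternary carbon stay untouched (the descriptor changes from S to R only through the priority rules, and a Payne rearrangement of this 2-substituted glycidol is degenerate).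

**Step 5**
Reactants: 9 (2R,5E,9E)-2-[2-(2-bromo-5-methoxy-3-methylphenyl)ethyl]-6,10,14-trimethylpentadeca-5,9,13-triene-1,2-diol
Product: 10 (2R,5E,9E)-2-[2-(2-bromo-5-methoxy-3-methylphenyl)ethyl]-2-hydroxy-6,10,14-trimethylpentadeca-5,9,13-trien-1-yl 4-methylbenzenesulfonate
Conditions: TsCl (1.1 equiv), Et3N (1.5 equiv), Bu2SnO (2 mol %), CH2Cl2, 0 °C to rt
Reagents that add atoms: 4-toluenesulfonyl chloride, Cc1ccc(cc1)S(Cl)(=O)=O
Why: Selective sulfonylation of the primary hydroxyl of a 1,2-diol through a catalytic dibutylstannylene acetal, the tertiary hydroxyl being too hindered to react.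

**Step 6**
Reactants: 10 (2R,5E,9E)-2-[2-(2-bromo-5-methoxy-3-methylphenyl)ethyl]-2-hydroxy-6,10,14-trimethylpentadeca-5,9,13-trien-1-yl 4-methylbenzenesulfonate
Product: 12 (3R,6E,10E)-1-(2-bromo-5-methoxy-3-methylphenyl)-3,7,11,15-tetramethylhexadeca-6,10,14-trien-3-ol, via terminal epoxide 11 (not isolated)
Conditions: LiBHEt3 (3 equiv), THF, 0 °C to rt; H2O
Reagents that add atoms: none
Why: Hydride reduction through an epoxide: LiBHEt3 deprotonates the tertiary hydroxyl, the alkoxide displaces the neighbouring primary tosylate to give epoxide 11, and hydride opens it by SN2 attack at the CH2 terminus to leave the C2 methyl group, so the C2–O bond is never broken and the configuration is retained, while the aryl bromide and the trisubstituted alkenes are inert to this reagent at 0 °C to room temperature.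

**Step 7**
Reactants: 12 (3R,6E,10E)-1-(2-bromo-5-methoxy-3-methylphenyl)-3,7,11,15-tetramethylhexadeca-6,10,14-trien-3-ol
Product: 13 (2R)-6-methoxy-2,8-dimethyl-2-[(3E,7E)-4,8,12-trimethyltrideca-3,7,11-trien-1-yl]-3,4-dihydro-2H-chromene ((R)-δ-tocotrienol methyl ether)
Conditions: Pd(OAc)2 (3 mol %), 2-(di-tert-butylphosphino)-1,1'-binaphthyl (4 mol %), Cs2CO3 (1.5 equiv), toluene, 80 °C
Reagents that add atoms: none
Why: Buchwald–Hartwig-type intramolecular aryl etherification: zerovalent palladium carrying the bulky di-tert-butyl(biaryl)phosphine inserts into the C8a–Br bond, Cs2CO3 deprotonates the palladium-bound tertiary hydroxyl, and C–O reductive elimination from the resulting aryl(alkoxo) complex of divalent palladium forms the O1–C8a bond. The pyran ring is closed as a six-membered ring by this reductive elimination from a seven-membered oxapalladacycle (Pd, C8a, C4a, C4, C3, C2, O). No stereocentre is created; C2 keeps its R configuration because none of its four bonds takes part, the oxygen acting only as the nucleophile. The step needs C–O coupling to win over β-hydride elimination, hydrodebromination and Heck insertion: the alkoxide has no hydrogen on its carbinol carbon, the bulky electron-rich ligand and the two ortho substituents of C8a (C8 methyl and C4a chain) accelerate reductive elimination, and the trisubstituted alkenes are remote and poor insertion partners. The closest known reaction type is the palladium-catalysed cyclisation of aryl bromides bearing pendant tertiary alcohols to 2,2-disubstituted chromans.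

**Step 8**
Reactants: 13 (2R)-6-methoxy-2,8-dimethyl-2-[(3E,7E)-4,8,12-trimethyltrideca-3,7,11-trien-1-yl]-3,4-dihydro-2H-chromene
Product: 14 (2R)-2,8-dimethyl-2-[(3E,7E)-4,8,12-trimethyltrideca-3,7,11-trien-1-yl]-3,4-dihydro-2H-chromen-6-ol ((R)-δ-tocotrienol)
Conditions: NaSEt (4 equiv), DMF, 130 °C, argon; then 1 M HCl
Reagents that add atoms: none
Why: Nucleophilic O-demethylation (SN2 at the methyl carbon) by ethanethiolate; the chroman ether oxygen sits between a tertiary and an aryl carbon and cannot be cleaved this way, and the isolated alkenes do not react with the thiolate.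

**Step 9**
Reactants: 14 (2R)-2,8-dimethyl-2-[(3E,7E)-4,8,12-trimethyltrideca-3,7,11-trien-1-yl]-3,4-dihydro-2H-chromen-6-ol
Product: 16 (2R)-6-hydroxy-2,8-dimethyl-2-[(3E,7E)-4,8,12-trimethyltrideca-3,7,11-trien-1-yl]-3,4-dihydro-2H-chromene-5-carbaldehyde, via 5-hydroxymethyl chromanol 15 (not isolated)
Conditions: MgCl2 (2 equiv), Et3N (4 equiv), (CH2O)n (6 equiv), MeCN, reflux; then 1 M HCl
Reagents that add atoms: paraformaldehyde (formaldehyde), C=O
Why: Magnesium-mediated ortho-formylation of a phenol (Casnati–Skattebøl reaction): the magnesium phenoxide delivers formaldehyde to the ortho carbon and the resulting salicyl alkoxide 15 is oxidised by a second formaldehyde through hydride transfer, and attack at C5 should be preferred over C7 because the cyclohexadienone-like intermediate then keeps the C4a=C8a double bond at the ring fusion, the bond-fixation (Mills–Nixon) preference known for 5,7-unsubstituted chromanols.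

**Compound list**
1 | 2-methylprop-2-en-1-ol (methallyl alcohol) | CC(=C)CO | starting material
2 | (2E,6E)-farnesyl bromide | CC(C)=CCC/C(C)=C/CC/C(C)=C/CBr | starting material
3 | dilithiated methallyl alcohol (lithium 2-(lithiomethyl)prop-2-en-1-olate) | [Li]CC(=C)CO[Li] | intermediate
4 | (5E,9E)-6,10,14-trimethyl-2-methylidenepentadeca-5,9,13-trien-1-ol | CC(C)=CCC/C(C)=C/CC/C(C)=C/CCC(=C)CO | intermediate
5 | [(2S)-2-[(3E,7E)-4,8,12-trimethyltrideca-3,7,11-trien-1-yl]oxiran-2-yl]methanol | CC(C)=CCC/C(C)=C/CC/C(C)=C/CC[C@@]1(CO)OC1 | intermediate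
6 | 4-bromo-3,5-dimethylanisole | COc1cc(C)c(Br)c(C)c1 | starting material
7 | 2-bromo-1-(bromomethyl)-5-methoxy-3-methylbenzene | COc1cc(C)c(Br)c(CBr)c1 | intermediate
8 | (2-bromo-5-methoxy-3-methylbenzyl)magnesium bromide | COc1cc(C)c(Br)c(C[Mg]Br)c1 | intermediate
9 | (2R,5E,9E)-2-[2-(2-bromo-5-methoxy-3-methylphenyl)ethyl]-6,10,14-trimethylpentadeca-5,9,13-triene-1,2-diol | CC(C)=CCC/C(C)=C/CC/C(C)=C/CC[C@@](CO)(O)CCc1cc(OC)cc(C)c1Br | intermediate
10 | (2R,5E,9E)-2-[2-(2-bromo-5-methoxy-3-methylphenyl)ethyl]-2-hydroxy-6,10,14-trimethylpentadeca-5,9,13-trien-1-yl 4-methylbenzenesulfonate | CC(C)=CCC/C(C)=C/CC/C(C)=C/CC[C@@](COS(=O)(=O)c1ccc(C)cc1)(O)CCc1cc(OC)cc(C)c1Br | intermediate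
11 | (2R)-2-[2-(2-bromo-5-methoxy-3-methylphenyl)ethyl]-2-[(3E,7E)-4,8,12-trimethyltrideca-3,7,11-trien-1-yl]oxirane | CC(C)=CCC/C(C)=C/CC/C(C)=C/CC[C@]1(CO1)CCc1cc(OC)cc(C)c1Br | intermediate
12 | (3R,6E,10E)-1-(2-bromo-5-methoxy-3-methylphenyl)-3,7,11,15-tetramethylhexadeca-6,10,14-trien-3-ol | CC(C)=CCC/C(C)=C/CC/C(C)=C/CC[C@@](C)(O)CCc1cc(OC)cc(C)c1Br | intermediate
13 | (2R)-6-methoxy-2,8-dimethyl-2-[(3E,7E)-4,8,12-trimethyltrideca-3,7,11-trien-1-yl]-3,4-dihydro-2H-chromene | CC(C)=CCC/C(C)=C/CC/C(C)=C/CC[C@]1(C)CCc2cc(OC)cc(C)c2O1 | intermediate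
14 | (2R)-2,8-dimethyl-2-[(3E,7E)-4,8,12-trimethyltrideca-3,7,11-trien-1-yl]-3,4-dihydro-2H-chromen-6-ol | CC(C)=CCC/C(C)=C/CC/C(C)=C/CC[C@]1(C)CCc2cc(O)cc(C)c2O1 | intermediate
15 | (2R)-5-(hydroxymethyl)-2,8-dimethyl-2-[(3E,7E)-4,8,12-trimethyltrideca-3,7,11-trien-1-yl]-3,4-dihydro-2H-chromen-6-ol | CC(C)=CCC/C(C)=C/CC/C(C)=C/CC[C@]1(C)CCc2c(CO)c(O)cc(C)c2O1 | intermediate
16 | (2R)-6-hydroxy-2,8-dimethyl-2-[(3E,7E)-4,8,12-trimethyltrideca-3,7,11-trien-1-yl]-3,4-dihydro-2H-chromene-5-carbaldehyde | CC(C)=CCC/C(C)=C/CC/C(C)=C/CC[C@]1(C)CCc2c(C=O)c(O)cc(C)c2O1 | target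

**Step count**
Total: 9 steps. Longest linear sequence: 8 steps (1, 2, 4, 5, 6, 7, 8, 9); the arene branch (step 3) joins at step 4.

**Steps most likely to fail**

Step 7. Oxidative addition of palladium into the C–Br bond flanked by the C8 methyl and the C4a chain may be slow, so that hydrodebromination or catalyst decay overtakes C–O reductive elimination. The fallback sets out from 12 and rejoins the route at 14. The bromide is exchanged for hydroxyl (n-BuLi, 2.2 equiv, THF, −78 °C; B(OMe)3; then NaOH/H2O2, 0 °C) to give 2-[(3R,6E,10E)-3-hydroxy-3,7,11,15-tetramethylhexadeca-6,10,14-trien-1-yl]-4-methoxy-6-methylphenol F1. Oxidation with PhI(OAc)2 in aqueous MeCN at 0 °C removes the O-methyl group as methanol and gives the hydroxyalkyl benzoquinone 2-[(3R,6E,10E)-3-hydroxy-3,7,11,15-tetramethylhexadeca-6,10,14-trien-1-yl]-6-methylcyclohexa-2,5-diene-1,4-dione F2, the quinone form of δ-tocotrienol. F2 would then be closed reductively (ascorbic acid with catalytic camphorsulfonic acid in MeOH at room temperature, or Zn/AcOH). The tertiary hydroxyl adds to the C1 carbonyl, the future C8a, to give a cyclic hemiketal, and reduction with loss of water aromatises it to chromanol 14. This is the reductive ring closure of tocopherylquinones to tocopherols. It forms the same O1–C8a bond with the side-chain oxygen kept as O1, so C2 should be retained as long as no acid strong enough to ionise the tertiary C–O bond is used; the enantiomeric purity of 14 would have to be checked. The sequence needs no palladium and skips compound 13 and step 8.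

Step 9. Formaldehyde may also be delivered to C7, and the salicyl alcohol stage may condense with a second chromanol to give diarylmethanes. The fallback sets out from 14 and rejoins at 16. Electrophilic iodination at low temperature (I2, morpholine, CH2Cl2, 0 °C) should give (2R)-5-iodo-2,8-dimethyl-2-[(3E,7E)-4,8,12-trimethyltrideca-3,7,11-trien-1-yl]-3,4-dihydro-2H-chromen-6-ol F3. It relies on the same intrinsic C5 preference, but under kinetic control, and any C7 isomer can be separated before the carbon is introduced. Deprotonation with MeMgCl, iodine–magnesium exchange with i-PrMgCl·LiCl (THF, −20 to 0 °C), quenching with DMF and aqueous acid would then give 16. No benzylic alcohol or quinone methide intermediate is involved.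

Step 1. The allyl-lithium may attack farnesyl bromide with allylic transposition, or undergo halogen–metal exchange and homocoupling, and some O-alkylation is possible. The fallback sets out from 2 and rejoins at 12. Alkylation of ethyl acetoacetate (NaOEt, EtOH) with 2 gives ethyl (4E,8E)-2-acetyl-5,9,13-trimethyltetradeca-4,8,12-trienoate F4. Saponification and decarboxylation (aq. NaOH, then acidification and warming) give (5E,9E)-6,10,14-trimethylpentadeca-5,9,13-trien-2-one F5 (farnesylacetone). Catalytic asymmetric Corey–Chaykovsky methylene transfer (dimethyloxosulfonium methylide, LaLi3 tris(binaphthoxide) with a triarylphosphine oxide additive, 5 Å MS, THF, room temperature) gives (2R)-2-methyl-2-[(3E,7E)-4,8,12-trimethyltrideca-3,7,11-trien-1-yl]oxirane F6. The catalyst antipode that delivers the R configuration is used; which antipode that is has not been assigned here and would be fixed by correlation with 12 from the main route. Opening of F6 with Grignard reagent 8 and CuI as in step 4 gives 12 directly. This replaces the allyl-lithium coupling by an enolate alkylation and sets C2 by a different reaction. It bypasses 4, 5, 9, 10 and 11, but the enantioselectivity is less secure for a dialkyl ketone and would have to be measured.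

**Further compounds**
F1 | step 7 | 2-[(3R,6E,10E)-3-hydroxy-3,7,11,15-tetramethylhexadeca-6,10,14-trien-1-yl]-4-methoxy-6-methylphenol | CC(C)=CCC/C(C)=C/CC/C(C)=C/CC[C@@](C)(O)CCc1cc(OC)cc(C)c1O
F2 | step 7 | 2-[(3R,6E,10E)-3-hydroxy-3,7,11,15-tetramethylhexadeca-6,10,14-trien-1-yl]-6-methylcyclohexa-2,5-diene-1,4-dione | CC(C)=CCC/C(C)=C/CC/C(C)=C/CC[C@@](C)(O)CCC1=CC(=O)C=C(C)C1=O
F3 | step 9 | (2R)-5-iodo-2,8-dimethyl-2-[(3E,7E)-4,8,12-trimethyltrideca-3,7,11-trien-1-yl]-3,4-dihydro-2H-chromen-6-ol | CC(C)=CCC/C(C)=C/CC/C(C)=C/CC[C@]1(C)CCc2c(I)c(O)cc(C)c2O1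
F4 | step 1 | ethyl (4E,8E)-2-acetyl-5,9,13-trimethyltetradeca-4,8,12-trienoate | CC(C)=CCC/C(C)=C/CC/C(C)=C/CC(C(C)=O)C(=O)OCC
F5 | step 1 | (5E,9E)-6,10,14-trimethylpentadeca-5,9,13-trien-2-one | CC(C)=CCC/C(C)=C/CC/C(C)=C/CCC(C)=O
F6 | step 1 | (2R)-2-methyl-2-[(3E,7E)-4,8,12-trimethyltrideca-3,7,11-trien-1-yl]oxirane | CC(C)=CCC/C(C)=C/CC/C(C)=C/CC[C@]1(C)CO1
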